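**Analysis of the target**

Germacrane numbering (C1–C15) is used for the target 27 and for every intermediate. Compound 27 is a ten-membered carbocycle (C1–C10) bridged by an oxygen between C3 and C10, which gives an oxolane (O, C3, C2, C1, C10) inside an 11-oxabicyclo[6.2.1]undecene. It carries a cis-fused α-methylene-γ-lactone across C6/C7 (O6–C12(=O)–C11(=C13)), a Z trisubstituted alkene C4=C5 with the C15 methyl, an (R)-2-methylbutanoate on O8, a hydroxymethyl group (C14) on C10 and a hemiketal hydroxyl on C3. The configuration is 3S,6S,7R,8R,10R with R in the ester. O6, C11 and O8 lie on one face of the carbocycle, the C10 oxygen is syn to O8 across C9, and C3 is not independent, because the oxolane can span the ring only with C3–C4 and C10–C9 cis. Sensitive points are the methylene lactone (Michael acceptor), the hemiketal (its open form is a Z-enone), the C6 acyloxy group (lost by elimination once a carbanion forms at C7), an 8-hydroxyl cis to C11 (lactone migration) and the α-centre of the ester. The difficulty is a medium ring with a Z alkene and four functionalised carbons (C6, C7, C8, C10) that tolerates no strong base once the lactone is in place. The strategy rests on the run C3(O)–C4(CH3)=C5–C6(O)–C7–C8(O): these are the six ring carbons of toluene cis-dihydrodiol 1, with both oxygens, the methyl group and the C4=C5 alkene already cis-configured. The C6=C7 alkene of 1 then needs carbon at C7 and oxygen at C6, both on the face of O8.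

**Retrosynthetic reasoning**

27 from 26, and 26 from 24 + 25. The O14 silyl ether is removed last and the O8–acyl bond is made just before. The ester is cut late because its α-centre is epimerisable and because a free 8-hydroxyl cis to C11 is where the lactone could migrate. In 24, O14 is silylated and O3 is tertiary, so O8 is the only hydroxyl that acylates.

24 from 23. The C8–H bond is cut to the ketone. C8 is the one centre of 1 that cannot be carried through, since the C3–C8 bond has to be broken at a carbinol carbon. It is regenerated by reagent-controlled reduction at a stage where the C3 ketone is masked as the hemiketal and the only other electrophile is the methylene lactone.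

23 from 22 from 21. The hemiketal O–C3 bond is opened to the hydroxy dione 22, and the two carbonyl carbons C3 and C8 are reconnected to the ring-fusion diol 21. The ten-membered ring is therefore not closed but released by glycol cleavage of a six-six bicycle. This avoids high dilution and any carbanion next to the C6 acyloxy group, and the C4=C5 alkene keeps the Z geometry it has in ring A. Cleaving C3–C8 before C2 and C9 are attached would instead leave two aldehyde carbons of similar reactivity and a C2–C3 ring closure that needs a strong base.

21 from 20 from 19. The C10–O and C14–O bonds go back to the C10=C14 methylidene, and O14 is then silylated. The oxygens are introduced on the rigid cis-fused bicycle, where the two faces of the exocyclic alkene differ, and not on the flexible ten-membered ring.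

19 from 16 (through 17 and 18). The C11=C13 bond is traced to the extra carboxyl on C11, which is lost by decarboxylation in the step that brings in C13. The second carbonyl carbon installed by the key step is thus used as the handle for the methylene group, and no lactone enolate is needed.

16 from 15. The C8–C9 bond is cut to an allylsilane tethered to C3 and a C8 ketone. The tether allows only a six-membered closure to the cis-fused ring B.

15 from 14, and 14 from 6 + 13. The C8 ketone comes from the alcohol, and the C2–C3 bond from 1,2-addition of Grignard reagent 13 to the C3 ketone of 6. C2 is attached here because C3 is a ketone only at this stage, and the cis-fused lactone directs the nucleophile to the opposite face.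

12 from 10 from 7. The five-carbon unit C2–C1–C10(=C14)–C9 is taken from 3-methylbut-3-en-1-ol (7). Its methyl group becomes C9 by directed lithiation and silylation, and its hydroxyl becomes the bromide.

6 from 5 from 4. The O8–acyl bond of the bis-lactone is cut selectively. Oxidation of the free 3-hydroxyl makes the C8 lactone an α-ketol ester, so that under equilibrating alcoholysis it opens while the C6 lactone stays closed.

4 from 3. The C7–C11 and O–C6 bonds are cut together. Forward, one oxidative radical cascade adds carbon and oxygen cis across C6=C7 and relays the configuration of C8 to C7 and C6.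

3 from 1 + 2. The malonate half-ester is placed on the less hindered 8-hydroxyl of 1 by acyl transfer from 2.

**Alternatives that were turned down**

Alternative 1: ring closure by olefin metathesis at C4=C5. The oxolane would be built first as a methyl ketal at C3, and the second-generation Grubbs catalyst would join a 2-propenyl group on C3 with a vinyl group on C6 to give the bridged ketal lactone A1.
- For: the ketal holds both alkenes on one side of the oxolane, C10 and C3 are fixed before ring closure, and A1 already carries the silyl ethers for a conventional end game.
- Against: the new alkene is trisubstituted, lies between a fully substituted ketal carbon and the lactone-bearing C6, and must be Z. Hindered 1,1-disubstituted partners react slowly, so oligomerisation competes, and the geometry is decided by ring strain and not by design. C6, C7, C8 and C10 must each be made beforehand by separate stereoselective steps, and C13 still has to be added by enolate chemistry.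
- Comparison: this plan is stronger on C10 and C3 and on convergence. The chosen route offers a Z alkene inherited from 1, C6 and C7 from a single step, and a ten-membered ring obtained by fragmentation.

Alternative 2: ring expansion by anionic oxy-Cope rearrangement. Ring A (C3–C8) would carry a vinyl group on C3 and an allenyl group on C8 at adjacent carbinol carbons. KH with 18-crown-6 gives the dialkoxide, whose [3,3] shift forms C1–C10, breaks C3–C8 and gives the ten-membered dione A2 with the C10 methylidene.
- For: it also avoids macrocyclisation and keeps the Z alkene, and it forms the ring and C1–C10 in one step. That is shorter than steps 7 to 9 and 13 here, and on this point it is the stronger plan.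
- Against: two different unsaturated nucleophiles must be added to a ring A dicarbonyl equivalent that aromatises easily. The product is a bis-enolate made with a strong base next to the C6 oxygen, so the lactone must be held back as a lactol acetal (as in A2) and re-oxidised, after which C13 still needs enolate chemistry.
- Comparison: A2 and dione 22 face the same later tasks at C8 and C10. The chosen route offers a neutral fragmentation, the lactone at its final oxidation level from step 2, the C10 oxygens set before ring expansion, and a built-in handle for C13.

Alternative 3: macrocyclisation by intramolecular nitrile oxide cycloaddition. NaOCl would oxidise a C8 aldoxime to the nitrile oxide, which adds across the C9=C10 methylidene, forming C8–C9 and O–C10 and giving the isoxazoline-bridged ring A3.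
- For: C8–C9, the quaternary C10–O centre and the ring arise in one step. The isoxazoline is a masked β-hydroxy ketone, so after N–O cleavage a hydroxyl-directed 1,3-syn reduction could set C8 from C10. That is a better-founded control of C8 than the reduction of 23, and on this point it is stronger.
- Against: a ten-membered ring must be closed by a cycloaddition that competes with nitrile oxide dimerisation. The C10 face is decided in a strained bridged transition state with no controlling element. Hypochlorite must spare the Z-enone, and the open-chain precursor with the Z-enone and cis-lactone has to be assembled first.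
- Comparison: the chosen route forms the ring by fragmentation and sets C10 on a rigid bicycle.

Key step: step 2

Remark on the chemistry: 1 and 25 are taken as commercial single enantiomers. Centres that are erased later (C11 in 6 and 14 to 18, C3 and C8 in 14 to 21) are drawn as the mechanism predicts; C11 is drawn with the ester trans to C8.

**Route**

Step 1
Reactants: 1 (1S,2R)-3-methylcyclohexa-3,5-diene-1,2-diol; 2 Meldrum's acid
Product: 3 C8 malonate half-ester of 1, 3-{[(1S,6R)-6-hydroxy-5-methylcyclohexa-2,4-dien-1-yl]oxy}-3-oxopropanoic acid
Conditions: 2 (1.05 equiv), MeCN, 65 °C, dilute, argon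
Reagents that add atoms: none
Why: Alcoholysis of Meldrum's acid (acyl transfer with loss of acetone) gives a malonic half-ester directly. The 8-hydroxyl reacts because the 3-hydroxyl is flanked by the methyl-bearing C4; moderate temperature and dilution limit dimerisation and dehydration of the dienol.

Step 2
Reactants: 3 C8 malonate half-ester
Product: 4 all-cis bis-γ-lactone (ring A C3–C8 with O8–CO and O6–CO lactones sharing C11 on C7, free 3-hydroxyl on the same face)
Conditions: Mn(OAc)3·2H2O (2.2 equiv), Cu(OAc)2·H2O (0.2 equiv), KOAc, degassed AcOH, 40–45 °C
Reagents that add atoms: none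
Why: Mn(OAc)3 binds the malonic half-ester as its enolate, and inner-sphere electron transfer gives the electrophilic malonyl radical at C11 (trivalent manganese becomes divalent). The radical closes the C8 lactone by 5-exo-trig attack on C7, the unsubstituted diene terminus, which leaves an allyl radical over C6–C5–C4; 6-endo attack at C6 would give an unstabilised radical. Divalent copper, regenerated by a second equivalent of Mn(OAc)3, oxidises the allyl radical to an allylcopper or allyl cation, and the free carboxyl on C11 captures C6 in a 5-exo closure of the second lactone; C4 is out of reach because a seven-membered bridge would be needed. C7 is set by the tether, since a γ-lactone can be fused to the six-membered ring only cis, so C11 enters on the face of O8. C6 is set in the same way by the second ring, and C11 has no freedom once both rings are closed. The closest known reactions are the Mn(OAc)3/Cu(OAc)2 oxidative cyclisation of unsaturated malonates and the carbolactonisation of alkenes and 1,3-dienes by malonic acid derivatives with the same oxidant. The step needs chemoselectivity for the malonate over the allylic 3-hydroxyl and over acid-promoted dehydration of the dienol, which buffered acetic acid, moderate temperature and the poor enolisability of the product should provide.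

Step 3
Reactants: 4 bis-lactone
Product: 5 3-oxo bis-lactone (enone C3(=O)–C4=C5)
Conditions: Dess–Martin periodinane, CH2Cl2, 0 °C to rt
Reagents that add atoms: none
Why: Dess–Martin oxidation of the only free hydroxyl (allylic, secondary). The C3 ketone turns the C8 lactone into an α-ketol ester, which step 4 exploits; no base is used because enolisation toward C8 would start aromatisation.

Step 4
Reactants: 5 3-oxo bis-lactone
Product: 6 α-hydroxy enone (3-oxo, 8-hydroxy, C6 lactone retained, allyl ester on C11)
Conditions: allyl alcohol/CH2Cl2 (1:1), DMAP (0.2 equiv), 0 °C to rt; AcOH quench before concentration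
Reagents that add atoms: allyl alcohol, C=CCO
Why: DMAP-catalysed transesterification (alcoholysis of a lactone) under equilibrating conditions. Acyl groups settle on the less acidic hydroxyl, so the lactone whose ring oxygen sits α to the ketone (O8) opens and the C6 lactone stays. The acid quench prevents re-closure on concentration.

Step 5
Reactants: 7 3-methylbut-3-en-1-ol
Product: 10 3-[(trimethylsilyl)methyl]but-3-en-1-ol, via dilithio derivative 8 (not isolated), via C,O-bis(trimethylsilyl) derivative 9 (not isolated)
Conditions: n-BuLi (2.1 equiv), TMEDA, Et2O, 0 °C to rt; Me3SiCl (2.2 equiv), −78 °C to rt; then dilute H2SO4, THF, rt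
Reagents that add atoms: chlorotrimethylsilane, C[Si](C)(C)Cl
Why: Alkoxide-directed allylic lithiation of the methyl group, C,O-bis-silylation and hydrolysis of the labile O–Si bond. This is the standard entry to 2-(silylmethyl)allyl building blocks.

Step 6
Reactants: 10 3-[(trimethylsilyl)methyl]but-3-en-1-ol
Product: 12 (4-bromo-2-methylidenebutyl)trimethylsilane, via mesylate 11 (not isolated)
Conditions: MsCl, Et3N, CH2Cl2, 0 °C; then LiBr, acetone, 50 °C
Reagents that add atoms: lithium bromide, [Li+].[Br-]
Why: Mesylation, then SN2 displacement by bromide at a primary carbon (Finkelstein type). The allylsilane is inert to both.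

Step 7
Reactants: 6 α-hydroxy enone; 12 (4-bromo-2-methylidenebutyl)trimethylsilane
Product: 14 3,8-diol whose C3 is a tertiary carbinol carrying the C2–C1–C10(=C14)–C9–SiMe3 chain anti to the lactone, via Grignard reagent 13 (not isolated)
Conditions: 12, Mg, THF, rt; CeCl3 (dried), THF, −78 °C; added to 6 pre-treated with LiN(SiMe3)2 (2.0 equiv), THF, −78 to −40 °C
Reagents that add atoms: none
Why: CeCl3-promoted Grignard 1,2-addition to a ketone (low basicity, no conjugate addition). LiN(SiMe3)2 first converts the malonate C–H and the 8-hydroxyl into a dianion whose ester carbonyls are switched off. The nucleophile enters C3 opposite the cis-fused lactone (chelated O8 in the carbonyl plane, axial C11 blocking the other face), so C2 ends anti and O3 syn to O8.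

Step 8
Reactants: 14 3,8-diol
Product: 15 8-ketone (α-hydroxy ketone with tertiary 3-hydroxyl)
Conditions: IBX, DMSO, rt
Reagents that add atoms: none
Why: IBX oxidises the secondary hydroxyl of a 1,2-diol to the α-hydroxy ketone without C–C cleavage, which a periodinane or a lead reagent could cause here. The neutral medium spares the β-acyloxy ketone.

Step 9
Reactants: 15 8-ketone
Product: 16 cis-fused tricyclic 3,8-diol (ring B: C3–C2–C1–C10(=C14)–C9–C8), allyl ester on C11
Conditions: Me2AlCl (2.5 equiv), CH2Cl2, −78 °C
Reagents that add atoms: none
Why: Intramolecular Hosomi–Sakurai allylation. Me2AlCl deprotonates the tertiary hydroxyl and chelates the α-alkoxy ketone, and the allylsilane tethered to C3 attacks C8 from the tether face in a six-membered closure. Ring B is therefore cis-fused, with both hydroxyls syn.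

Step 10
Reactants: 16 tricyclic diol allyl ester
Product: 19 α-methylene lactone 3,8-diol, via α-carboxy lactone 17 (not isolated), via Mannich base 18 (not isolated)
Conditions: Pd(PPh3)4 (5 mol %), Et2NH (2.5 equiv), THF, rt; then paraformaldehyde, NaOAc/AcOH, 60 °C
Reagents that add atoms: formaldehyde (as paraformaldehyde), C=O
Why: Deallylation by zerovalent palladium, with Et2NH as allyl acceptor, frees the α-carboxy lactone. Its Mannich base with formaldehyde undergoes decarboxylative elimination, the classical α-methylenation of α-carboxy lactones, so the extra carboxyl from step 2 leaves as C13 enters.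

Step 11
Reactants: 19 α-methylene lactone diol
Product: 20 3,8,10,14-tetraol (10-hydroxyl syn to the ring-fusion hydroxyls)
Conditions: OsO4 (2 mol %), N-methylmorpholine N-oxide (1.1 equiv), acetone/H2O, 0 °C
Reagents that add atoms: osmium tetroxide, O=[Os](=O)(=O)=O; N-methylmorpholine N-oxide, C[N+]1([O-])CCOCC1
Why: Catalytic syn-dihydroxylation; OsO4 prefers the electron-rich, unhindered exocyclic alkene over the acrylate and the shielded ring alkene. In the cis-fused bicycle the C8–C7 bond is axial on ring B, so osmylation should occur by equatorial attack anti to it. This places the C10 oxygen on the face of the ring-fusion hydroxyls, which is the C10 configuration of 27.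

Step 12
Reactants: 20 tetraol
Product: 21 14-O-tert-butyldimethylsilyl triol
Conditions: t-BuMe2SiCl (1.1 equiv), imidazole, DMF, 0 °C
Reagents that add atoms: tert-butyldimethylsilyl chloride, CC(C)(C)[Si](C)(C)Cl
Why: Silylation of the only primary hydroxyl. It blocks cleavage of the C10/C14 diol in step 13 and acylation of O14 in step 15.

Step 13
Reactants: 21 14-O-silyl triol
Product: 23 3,10-epoxy hemiketal 8-ketone (oxabicycle with 4Z alkene), via ten-membered 3,8-dione 22 (not isolated)
Conditions: Pb(OAc)4 (1.1 equiv), CH2Cl2, −20 to 0 °C
Reagents that add atoms: none
Why: Criegee glycol cleavage of the cis ring-fusion diol breaks C3–C8 and expands the bicycle to the ten-membered 3,8-dione, with the Z alkene inherited from ring A. The free 10-hydroxyl then adds across the ring to the C3 ketone (five-membered hemiketal), which can form only with C3–C4 and C10–C9 cis on the oxolane; this fixes C3.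

Step 14
Reactants: 23 hemiketal 8-ketone
Product: 24 (8R)-alcohol
Conditions: (S)-Me-CBS oxazaborolidine (1.0 equiv), catecholborane (3 equiv), CH2Cl2/toluene, −78 to −40 °C
Reagents that add atoms: none
Why: Corey–Bakshi–Shibata reduction with catecholborane, which neither reduces the methylene lactone nor hydroborates. The (S)-catalyst treats the branched C7 side as the large group and should deliver hydride to give the 8R alcohol, syn to the C10 oxygen. The hemiketal keeps the C3 ketone masked.

Step 15
Reactants: 24 (8R)-alcohol; 25 (R)-2-methylbutanoic acid
Product: 26 8-O-[(R)-2-methylbutanoyl] 14-O-silyl ether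
Conditions: DCC, DMAP (0.2 equiv), CH2Cl2, 0 °C to rt
Reagents that add atoms: none
Why: Steglich esterification of the only reactive hydroxyl (secondary O8; O3 is a tertiary hemiketal hydroxyl). Carbodiimide activation at low temperature with little DMAP avoids ketene formation and keeps the α-centre of the acid.

Step 16
Reactants: 26 ester silyl ether
Product: 27 target (CNP0328225.2)
Conditions: HF·pyridine, pyridine/THF, 0 °C to rt
Reagents that add atoms: none
Why: Fluoride cleavage of the primary silyl ether under buffered conditions that leave the ester, hemiketal and methylene lactone untouched.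

**Compound list**

1 | (1S,2R)-3-methylcyclohexa-3,5-diene-1,2-diol | O[C@H]1C=CC=C(C)[C@H]1O | starting material
2 | Meldrum's acid | CC1(C)OC(=O)CC(=O)O1 | starting material
3 | C8 malonate half-ester of 1 | OC(=O)CC(=O)O[C@H]1C=CC=C(C)[C@H]1O | intermediate
4 | all-cis bis-γ-lactone, free 3-hydroxyl | O=C1O[C@H]2C=C(C)[C@@H](O)[C@H]3OC(=O)[C@@H]1[C@@H]23 | intermediate
5 | 3-oxo bis-lactone | O=C1O[C@H]2C=C(C)C(=O)[C@H]3OC(=O)[C@@H]1[C@@H]23 | intermediate
6 | α-hydroxy enone, C6 lactone, allyl ester on C11 | O=C1O[C@H]2C=C(C)C(=O)[C@@H](O)[C@H]2[C@@H]1C(=O)OCC=C | intermediate
7 | 3-methylbut-3-en-1-ol | C=C(C)CCO | starting material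
8 | dilithio derivative of 7 | [Li]CC(=C)CCO[Li] | intermediate
9 | trimethyl{2-methylidene-4-[(trimethylsilyl)oxy]butyl}silane | C[Si](C)(C)CC(=C)CCO[Si](C)(C)C | intermediate
10 | 3-[(trimethylsilyl)methyl]but-3-en-1-ol | C[Si](C)(C)CC(=C)CCO | intermediate
11 | 3-[(trimethylsilyl)methyl]but-3-en-1-yl methanesulfonate | C[Si](C)(C)CC(=C)CCOS(C)(=O)=O | intermediate
12 | (4-bromo-2-methylidenebutyl)trimethylsilane | C[Si](C)(C)CC(=C)CCBr | intermediate
13 | {3-[(trimethylsilyl)methyl]but-3-en-1-yl}magnesium bromide | C[Si](C)(C)CC(=C)CC[Mg]Br | intermediate
14 | 3,8-diol with C3 side chain, allyl ester | O=C1O[C@H]2C=C(C)[C@](O)(CCC(=C)C[Si](C)(C)C)[C@@H](O)[C@H]2[C@@H]1C(=O)OCC=C | intermediate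
15 | 8-ketone of 14 | O=C1O[C@H]2C=C(C)[C@](O)(CCC(=C)C[Si](C)(C)C)C(=O)[C@H]2[C@@H]1C(=O)OCC=C | intermediate
16 | cis-fused tricyclic 3,8-diol, allyl ester | O=C1O[C@H]2C=C(C)[C@]3(O)CCC(=C)C[C@]3(O)[C@H]2[C@@H]1C(=O)OCC=C | intermediate
17 | α-carboxy lactone | O=C1O[C@H]2C=C(C)[C@]3(O)CCC(=C)C[C@]3(O)[C@H]2[C@@H]1C(=O)O | intermediate
18 | Mannich base (C11 bearing CO2H and CH2NEt2) | O=C1O[C@H]2C=C(C)[C@]3(O)CCC(=C)C[C@]3(O)[C@H]2[C@@]1(CN(CC)CC)C(=O)O | intermediate
19 | α-methylene lactone 3,8-diol | O=C1O[C@H]2C=C(C)[C@]3(O)CCC(=C)C[C@]3(O)[C@H]2C1=C | intermediate
20 | 3,8,10,14-tetraol | O=C1O[C@H]2C=C(C)[C@]3(O)CC[C@](O)(CO)C[C@]3(O)[C@H]2C1=C | intermediate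
21 | 14-O-TBS triol | O=C1O[C@H]2C=C(C)[C@]3(O)CC[C@](O)(CO[Si](C)(C)C(C)(C)C)C[C@]3(O)[C@H]2C1=C | intermediate
22 | ten-membered (4Z)-3,8-dione, 10-hydroxy, 14-OTBS | C=C1C(=O)O[C@H]2/C=C(/C)C(=O)CC[C@](O)(CO[Si](C)(C)C(C)(C)C)CC(=O)[C@@H]12 | intermediate
23 | 3,10-epoxy hemiketal 8-ketone, 14-OTBS | C=C1C(=O)O[C@H]2/C=C(/C)[C@]3(O)CC[C@](CO[Si](C)(C)C(C)(C)C)(CC(=O)[C@@H]12)O3 | intermediate
24 | (8R)-alcohol, 14-OTBS | C=C1C(=O)O[C@H]2/C=C(/C)[C@]3(O)CC[C@](CO[Si](C)(C)C(C)(C)C)(C[C@@H](O)[C@@H]12)O3 | intermediate
25 | (R)-2-methylbutanoic acid | CC[C@@H](C)C(=O)O | starting material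
26 | 8-O-[(R)-2-methylbutanoyl], 14-OTBS | C=C1C(=O)O[C@H]2/C=C(/C)[C@]3(O)CC[C@](CO[Si](C)(C)C(C)(C)C)(C[C@@H](OC(=O)[C@H](C)CC)[C@@H]12)O3 | intermediate
27 | CNP0328225.2 | C=C1C(=O)O[C@H]2/C=C(/C)[C@]3(O)CC[C@](CO)(C[C@@H](OC(=O)[C@H](C)CC)[C@@H]12)O3 | target

**Step count and risk**

Total: 16 steps. Longest linear sequence: 14 steps (steps 1–4 and 7–16); the side chain 12 is made in 2 steps (5, 6).

Step 2 (key step). The likely failure is slow 5-exo closure, because the ester tether prefers the rotamer in which C11 cannot reach C7. The malonyl radical is then consumed intermolecularly, while the acid medium dehydrates the dienol to aromatics; loss of a proton from the oxidised allyl intermediate instead of lactonisation is a further risk. Fallback, from 1 and returning at 4: 1 is acylated at O8 with methyl malonyl chloride and pyridine at −20 °C to give the methyl malonate F1. Iodination with NIS and catalytic Et3N gives the iodomalonate F2. Iodine-atom-transfer cyclisation ((Bu3Sn)2 catalytic, light, benzene, 80 °C) gives the C8 lactone allylic iodide F3. On continued heating the ester carbonyl displaces the iodide with inversion and loses iodomethane, which closes the C6 lactone to 4.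

Step 4. Ring opening may be incomplete or reverse on concentration, the C6 lactone may open in competition, and DMAP may enolise the α-ketol toward C8, which leads to loss of the C6 carboxylate and aromatisation. Fallback, from 4 and returning at 6, with the lactones differentiated before the ketone exists: 4 is equilibrated with allyl alcohol and catalytic K2CO3, then treated with 2,2-dimethoxypropane and camphorsulfonic acid. Only the isomer with a free cis-3,8-diol is trapped, as the acetonide F4 with the C6 lactone closed. Aqueous AcOH gives the diol F5, and MnO2 oxidises the allylic 3-hydroxyl selectively to 6.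

Step 7. The reagent may act as a base instead of adding to the hindered, dianionic ketone, and a transient C8 alkoxide may attack the malonate ester and re-close to 5. Fallback, from 6 and returning at 14: Et3SiOTf and 2,6-lutidine give the silyl ether F6, which has no alkoxide. The same Grignard reagent with CeCl3 gives the adduct F7 (polar Felkin–Anh control should favour the same face), and HF·pyridine removes the silyl group to give 14.

Step 11. Osmylation may occur from the other face of ring B if the bicycle populates the alternative chair (axial 8-hydroxyl instead of axial C7), and over-oxidation at the acrylate or at C4=C5 is possible. Fallback, from 19 and returning at 24, with the dihydroxylation deferred and directed by the 8-hydroxyl: Pb(OAc)4 on 19 gives the ten-membered dione F8. LiAlH(O-t-Bu)3 at −78 °C reduces the saturated C8 ketone to the hydroxy enone F9. Stoichiometric OsO4 with TMEDA in CH2Cl2 at −78 °C, directed by hydrogen bonding, dihydroxylates C10=C14 syn to the 8-hydroxyl, and the product closes to the hemiketal triol F10. Silylation with t-BuMe2SiCl and imidazole gives 24. This fallback depends on the reduction of F8 giving the 8R alcohol.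

Step 14. The intrinsic facial bias of the bridged ketone may oppose the catalyst (mismatched pair), which would give poor selectivity or the C8 epimer. Fallback, from 23 and returning at 26: the 8S selectivity is used deliberately ((R)-Me-CBS oxazaborolidine with catecholborane, or NaBH4 if the substrate bias suffices) to make the 8-epi alcohol F11. Mitsunobu esterification with 25 (PPh3, DIAD, toluene, 0 °C) then inverts C8 and installs the ester in one step.

**Further compounds**

F1 | step 2 | methyl malonate of 1 at O8 | COC(=O)CC(=O)O[C@H]1C=CC=C(C)[C@H]1O
F2 | step 2 | iodomalonate of 1 at O8 (both epimers at the iodo carbon) | COC(=O)C(I)C(=O)O[C@H]1C=CC=C(C)[C@H]1O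
F3 | step 2 | C8 lactone with methyl ester on C11 and allylic iodide at C6 (trans to C11) | COC(=O)[C@@H]1C(=O)O[C@@H]2[C@H](O)C(C)=C[C@@H](I)[C@H]12
F4 | step 4 | 3,8-acetonide of the C6 lactone allyl ester | O=C1O[C@H]2C=C(C)[C@H]3OC(C)(C)O[C@H]3[C@H]2[C@@H]1C(=O)OCC=C
F5 | step 4 | cis-3,8-diol of the C6 lactone allyl ester | O=C1O[C@H]2C=C(C)[C@@H](O)[C@@H](O)[C@H]2[C@@H]1C(=O)OCC=C
F6 | step 7 | 8-O-triethylsilyl ether of 6 | O=C1O[C@H]2C=C(C)C(=O)[C@@H](O[Si](CC)(CC)CC)[C@H]2[C@@H]1C(=O)OCC=C
F7 | step 7 | 8-O-triethylsilyl ether of 14 | O=C1O[C@H]2C=C(C)[C@](O)(CCC(=C)C[Si](C)(C)C)[C@@H](O[Si](CC)(CC)CC)[C@H]2[C@@H]1C(=O)OCC=C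
F8 | step 11 | ten-membered (4Z)-3,8-dione with C10 methylidene and methylene lactone | C=C1C(=O)O[C@H]2/C=C(/C)C(=O)CCC(=C)CC(=O)[C@@H]12
F9 | step 11 | (8R)-8-hydroxy (4Z)-3-enone with C10 methylidene | C=C1C(=O)O[C@H]2/C=C(/C)C(=O)CCC(=C)C[C@@H](O)[C@@H]12
F10 | step 11 | 3,10-epoxy hemiketal 8,14-diol | C=C1C(=O)O[C@H]2/C=C(/C)[C@]3(O)CC[C@](CO)(C[C@@H](O)[C@@H]12)O3
F11 | step 14 | (8S)-alcohol, C8 epimer of 24 | C=C1C(=O)O[C@H]2/C=C(/C)[C@]3(O)CC[C@](CO[Si](C)(C)C(C)(C)C)(C[C@H](O)[C@@H]12)O3
A1 | alternative 1 | bridged methyl ketal lactone with Z C4=C5 alkene, 8-OTES, 14-OTBS | C1C(=O)O[C@H]2/C=C(/C)[C@]3(OC)CC[C@](CO[Si](C)(C)C(C)(C)C)(C[C@@H](O[Si](CC)(CC)CC)[C@@H]12)O3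
A2 | alternative 2 | (Z)-cyclodec-4-ene-3,8-dione with 10-methylidene and fused methyl lactol acetal | C1[C@@H](OC)O[C@H]2/C=C(/C)C(=O)CCC(=C)CC(=O)[C@@H]12
A3 | alternative 3 | isoxazoline-bridged ten-membered (Z)-enone lactone, 14-OTBS | C1C(=O)O[C@H]2/C=C(/C)C(=O)CC[C@]3(CO[Si](C)(C)C(C)(C)C)CC(=NO3)[C@@H]12
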